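**Strategy.** The γ-lactone ring (O6–C6–C7–C11–C12, germacranolide numbering) is treated as a formal [3+2] adduct of a glycolate carbonate, in which C6–O6–C12 is already joined, and the C7=C11 bond of a (Z)-γ-silyloxy enoate whose C8 stereocentre comes from a glycidyl ether. One anionic operation does both jobs: a Michael addition (C6–C7), then a Dieckmann-type acylation of the resulting ester enolate by the carbonate (C11–C12). It builds the lactone with its C6 and C7 stereocentres. The precursors are the enoate and S-ethyl (methoxycarbonyloxy)thioacetate. The extra tert-butoxycarbonyl group on C11 later becomes the exocyclic methylene, and the ten-membered ring is closed at C4=C5 by metathesis.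

Key step: step 12

Remark: germacranolide numbering of the target is used for all intermediates (C1–C10 ring carbons, C11–C13 lactone carbons, C14 formyl carbon, C15 hydroxymethyl carbon, O6 and O8 the oxygens on C6 and C8). Compound 5 is assumed to be commercially available; otherwise it is one etherification from (S)-glycidol.

Step 1
Reactants: 1 2-methylidenepropane-1,3-diol
Product: 2 2-{[(tert-butyldiphenylsilyl)oxy]methyl}prop-2-en-1-ol
Conditions: TBDPSCl (1 equiv), imidazole, THF, 0 °C
Reagents that add atoms: tert-butyl(chloro)diphenylsilane, CC(C)(C)[Si](Cl)(c1ccccc1)c1ccccc1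
Why: Statistical mono-silylation of a symmetrical diol (silyl ether formation) should give the mono-ether, which is separable from diol and bis-ether.

Step 2
Reactants: 2 2-{[(tert-butyldiphenylsilyl)oxy]methyl}prop-2-en-1-ol
Product: 4 4-{[(tert-butyldiphenylsilyl)oxy]methyl}pent-4-enal, via allyl vinyl ether 3 (not isolated)
Conditions: ethyl vinyl ether (excess), Hg(OAc)2 (cat.), reflux; evaporate; toluene, 150 °C (sealed tube)
Reagents that add atoms: ethyl vinyl ether, C=COCC
Why: Mercury-catalysed transvinylation followed by a thermal [3,3]-sigmatropic Claisen rearrangement should deliver C1–C3 and leave the 1,1-disubstituted C4 olefin.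

Step 3
Reactants: 5 (R)-4-methoxybenzyl glycidyl ether; 6 triethyl phosphonoacetate
Product: 8 (5R)-3-(diethoxyphosphoryl)-5-{[(4-methoxybenzyl)oxy]methyl}oxolan-2-one, via hydroxy phosphonate ester 7 (not isolated)
Conditions: 6, NaH, THF, 0 °C → rt; then 5, 65 °C; aq. HCl work-up
Reagents that add atoms: none
Why: SN2 opening of the terminal epoxide at C9 by the phosphonoacetate anion and lactonisation of the C8 alkoxide onto the ethyl ester should give the phosphono lactone, with C8 retained from 5.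

Step 4
Reactants: 8 (5R)-3-(diethoxyphosphoryl)-5-{[(4-methoxybenzyl)oxy]methyl}oxolan-2-one; 4 4-{[(tert-butyldiphenylsilyl)oxy]methyl}pent-4-enal
Product: 9 (3E,5R)-3-(4-{[(tert-butyldiphenylsilyl)oxy]methyl}pent-4-en-1-ylidene)-5-{[(4-methoxybenzyl)oxy]methyl}oxolan-2-one
Conditions: 8, NaH, THF, 0 °C; then 4, 0 °C → rt
Reagents that add atoms: none
Why: Horner–Wadsworth–Emmons olefination of an α-phosphono lactone should favour the (E)-alkylidene lactone, which is the required C1=C10 geometry (C14 trans to C2).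

Step 5
Reactants: 9 (3E,5R)-alkylidene lactone
Product: 10 (2R,4E)-8-{[(tert-butyldiphenylsilyl)oxy]methyl}-4-(hydroxymethyl)-1-[(4-methoxybenzyl)oxy]nona-4,8-dien-2-ol
Conditions: i-Bu2AlH (DIBAL-H), CH2Cl2, −78 → 0 °C; Rochelle salt work-up
Reagents that add atoms: none
Why: 1,2-Reduction of the unsaturated lactone by the aluminium hydride should open it to the C14/C8 diol without touching the olefin geometry.

Step 6
Reactants: 10 (2R,4E)-diol
Product: 11 (2R,4E)-2-[(tert-butyldimethylsilyl)oxy]-4-{[(tert-butyldimethylsilyl)oxy]methyl}-8-{[(tert-butyldiphenylsilyl)oxy]methyl}-1-[(4-methoxybenzyl)oxy]nona-4,8-diene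
Conditions: TBSOTf, 2,6-lutidine, CH2Cl2, −78 → 0 °C
Reagents that add atoms: tert-butyldimethylsilyl triflate, CC(C)(C)[Si](C)(C)OS(=O)(=O)C(F)(F)F
Why: Silyl triflate with a hindered base should silylate both the primary allylic and the secondary hydroxyl (silyl ether formation).

Step 7
Reactants: 11 bis-TBS ether
Product: 12 (2R,4E)-2-[(tert-butyldimethylsilyl)oxy]-4-{[(tert-butyldimethylsilyl)oxy]methyl}-8-{[(tert-butyldiphenylsilyl)oxy]methyl}nona-4,8-dien-1-ol
Conditions: DDQ, CH2Cl2/pH 7 buffer, 0 °C → rt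
Reagents that add atoms: none
Why: Oxidative cleavage of the 4-methoxybenzyl ether by DDQ should free the C7 hydroxyl and leave the silyl ethers and olefins untouched.

Step 8
Reactants: 12 primary alcohol
Product: 13 (2R,4E)-2-[(tert-butyldimethylsilyl)oxy]-4-{[(tert-butyldimethylsilyl)oxy]methyl}-8-{[(tert-butyldiphenylsilyl)oxy]methyl}nona-4,8-dienal
Conditions: Dess–Martin periodinane, NaHCO3, CH2Cl2, 0 °C → rt
Reagents that add atoms: none
Why: Buffered Dess–Martin oxidation should give the α-silyloxy aldehyde without epimerisation at C8.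

Step 9
Reactants: 13 α-silyloxy aldehyde
Product: 14 tert-butyl (2Z,4R,6E)-4-[(tert-butyldimethylsilyl)oxy]-6-{[(tert-butyldimethylsilyl)oxy]methyl}-10-{[(tert-butyldiphenylsilyl)oxy]methyl}undeca-2,6,10-trienoate
Conditions: tert-butyl (diphenoxyphosphoryl)acetate, NaH, THF, −78 → −20 °C
Reagents that add atoms: tert-butyl (diphenoxyphosphoryl)acetate, CC(C)(C)OC(=O)CP(=O)(Oc1ccccc1)Oc1ccccc1
Why: Horner–Wadsworth–Emmons olefination with a diaryl phosphonoacetate is Z-selective and should give the (Z)-C7=C11 enoate needed for stereocontrol in step 12.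

Step 10
Reactants: 15 glycolic acid
Product: 16 2-[(methoxycarbonyl)oxy]acetic acid
Conditions: ClCO2Me, pyridine, THF, 0 °C → rt; acidic aq. work-up
Reagents that add atoms: methyl chloroformate, COC(=O)Cl
Why: O-acylation of the hydroxyl by the chloroformate (carbonate formation) installs the O6–C12 bond; any mixed anhydride is hydrolysed on work-up.

Step 11
Reactants: 16 2-[(methoxycarbonyl)oxy]acetic acid
Product: 17 S-ethyl 2-[(methoxycarbonyl)oxy]ethanethioate
Conditions: EtSH, DCC, DMAP (cat.), CH2Cl2, 0 °C → rt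
Reagents that add atoms: ethanethiol, CCS
Why: Steglich-type carbodiimide coupling should give the thioester, whose C5 can later be reduced selectively.

Step 12
Reactants: 14 (Z)-enoate; 17 S-ethyl 2-[(methoxycarbonyl)oxy]ethanethioate
Product: 19 lactone thioester (tert-butyl 2-oxooxolane-3-carboxylate with the S-ethyl thiocarboxylate on C6 and the C8–C4 chain on C7; 6,7-trans; C11 epimers), via Michael adduct 18 (not isolated)
Conditions: LiN(SiMe3)2 (1.1 equiv) added to 14 + 17, THF, −78 °C; then LiN(SiMe3)2 (1.1 equiv), −78 → 0 °C; AcOH quench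
Reagents that add atoms: none
Why: Proposed new method: the thioester enolate of 17 adds through C6 to C7 of the (Z)-enoate 14 (Michael addition), and the tert-butyl ester enolate at C11 formed in this way, kept alive by the second equivalent of base, attacks the carbonate carbonyl C12 that already hangs on O6 and expels methoxide, the malonate-type anion of 19 being the thermodynamic sink. The closest known reaction types are the Michael–Dieckmann annulation of glycolates and thioglycolates with acrylates and the C-acylation of ester enolates by dialkyl carbonates. The γ-lactone ring (O6, C6, C7, C11, C12) is closed by a 5-exo-trig nucleophilic acyl substitution at C12. C7 is controlled by C8: allylic 1,3-strain in the (Z)-enoate holds H8 in the alkene plane and the enolate should come in anti to the C9 chain, which puts C6 syn to O8 along the zigzag C9–C8–C7–C11; C6 is epimerisable next to the thioester and should settle trans to the C7 side chain on the lactone, while C11 remains a removable mixture. The step needs the Michael addition to outrun the 1,2-carbonate shift (Chan-type) of the enolate of 17 and needs acylation at C12 only; low temperature, the soft thioester enolate, the hindered tert-butyl ester and the five-membered transition state are relied on for this.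

Step 13
Reactants: 19 lactone thioester
Product: 20 lactone aldehyde (C5 formyl group on C6)
Conditions: Et3SiH, Pd/C (10 %), CH2Cl2, rt
Reagents that add atoms: none
Why: Fukuyama reduction should convert the thioester into the aldehyde in the presence of the lactone, the tert-butyl ester and the silyl ethers.

Step 14
Reactants: 20 lactone aldehyde
Product: 21 vinyl lactone (C5 vinyl group on C6; diene for ring closure)
Conditions: Ph3PCH3Br, KN(SiMe3)2 (excess ylide), THF, −78 → 0 °C
Reagents that add atoms: methyltriphenylphosphonium bromide, C[P+](c1ccccc1)(c1ccccc1)c1ccccc1.[Br-]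
Why: Wittig methylenation should give the vinyl group; the first equivalent of ylide only deprotonates the acidic C11–H, and C6 stays in the more stable trans arrangement.

Step 15
Reactants: 21 vinyl lactone
Product: 22 ten-membered carbocycle (tert-butyl ester on C11; C8–OTBS, C14–OTBS, C15–OTBDPS; both ring olefins cis in the ring)
Conditions: second-generation Hoveyda–Grubbs catalyst, RuCl2(H2IMes)(=CH-C6H4-2-O-i-Pr) (cat.), toluene (1 mM), 80 °C
Reagents that add atoms: none
Why: Ring-closing olefin metathesis between the C5 vinyl group and the 1,1-disubstituted C4 olefin should close the ring at C4=C5, the ten-membered ring and the trans-fused lactone allowing only the ring-cis alkene.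

Step 16
Reactants: 22 ten-membered carbocycle
Product: 25 α-methylene lactone (C11=C13 installed; silyl ethers as in 22), via carboxylic acid 23 (not isolated), via Mannich base 24 (not isolated)
Conditions: TMSOTf, 2,6-lutidine, CH2Cl2, 0 °C; aq. work-up; then 37 % aq. HCHO, Et2NH, THF, rt; AcOH/NaOAc, 60 °C
Reagents that add atoms: formaldehyde, C=O
Why: Silyl triflate cleaves the tert-butyl ester without harming silyl ethers, and the α-carboxy lactone should undergo a Mannich reaction and decarboxylative elimination to the α-methylene lactone.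

Step 17
Reactants: 25 α-methylene lactone
Product: 26 C8,C14-diol (C15–OTBDPS retained)
Conditions: 48 % aq. HF, MeCN, 0 °C
Reagents that add atoms: none
Why: Acidic fluoride desilylation should remove both tert-butyldimethylsilyl ethers faster than the tert-butyldiphenylsilyl ether and avoids the basic conditions that could trigger translactonisation to O8.

Step 18
Reactants: 26 C8,C14-diol
Product: 27 hydroxy enal (C14 aldehyde, free C8–OH)
Conditions: MnO2, CH2Cl2, rt
Reagents that add atoms: none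
Why: Manganese dioxide oxidises only the primary allylic C14 alcohol, giving the (E)-enal and leaving the non-allylic C8 hydroxyl.

Step 19
Reactants: 27 hydroxy enal
Product: 28 15-O-tert-butyldiphenylsilyl ether of the target
Conditions: (S)-2-methylbutanoic anhydride, DMAP (cat.), pyridine, CH2Cl2, 0 °C → rt
Reagents that add atoms: (S)-2-methylbutanoic anhydride, CC[C@H](C)C(=O)OC(=O)[C@@H](C)CC
Why: DMAP-catalysed acylation of the only free hydroxyl with the anhydride should give the C8 ester with retention at C8 and without epimerising the acyl α-centre.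

Step 20
Reactants: 28 15-O-silyl ether of the target
Product: 29 target compound
Conditions: HF·pyridine, pyridine/THF, 0 °C → rt
Reagents that add atoms: none
Why: Buffered fluoride desilylation should cleave the primary allylic silyl ether and is tolerated by the enal, the ester and the α-methylene lactone.

**Compound list**

1 | 2-methylidenepropane-1,3-diol | C=C(CO)CO | starting material
2 | 2-{[(tert-butyldiphenylsilyl)oxy]methyl}prop-2-en-1-ol | C=C(CO)CO[Si](c1ccccc1)(c1ccccc1)C(C)(C)C | intermediate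
3 | allyl vinyl ether of 2 (not isolated) | C=COCC(=C)CO[Si](c1ccccc1)(c1ccccc1)C(C)(C)C | intermediate
4 | 4-{[(tert-butyldiphenylsilyl)oxy]methyl}pent-4-enal | O=CCCC(=C)CO[Si](c1ccccc1)(c1ccccc1)C(C)(C)C | intermediate
5 | (R)-2-{[(4-methoxybenzyl)oxy]methyl}oxirane | COc1ccc(COC[C@H]2CO2)cc1 | starting material
6 | triethyl phosphonoacetate | CCOC(=O)CP(=O)(OCC)OCC | starting material
7 | ethyl (4R)-2-(diethoxyphosphoryl)-4-hydroxy-5-[(4-methoxybenzyl)oxy]pentanoate (C2 epimers; not isolated) | CCOC(=O)C(C[C@@H](O)COCc1ccc(OC)cc1)P(=O)(OCC)OCC | intermediate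
8 | (5R)-3-(diethoxyphosphoryl)-5-{[(4-methoxybenzyl)oxy]methyl}oxolan-2-one (C3 epimers) | O=C1O[C@@H](COCc2ccc(OC)cc2)CC1P(=O)(OCC)OCC | intermediate
9 | (3E,5R)-3-(4-{[(tert-butyldiphenylsilyl)oxy]methyl}pent-4-en-1-ylidene)-5-{[(4-methoxybenzyl)oxy]methyl}oxolan-2-one | C=C(CO[Si](c1ccccc1)(c1ccccc1)C(C)(C)C)CC/C=C2/C(=O)O[C@@H](COCc1ccc(OC)cc1)C2 | intermediate
10 | (2R,4E)-8-{[(tert-butyldiphenylsilyl)oxy]methyl}-4-(hydroxymethyl)-1-[(4-methoxybenzyl)oxy]nona-4,8-dien-2-ol | C=C(CO[Si](c1ccccc1)(c1ccccc1)C(C)(C)C)CC/C=C(/CO)C[C@@H](O)COCc1ccc(OC)cc1 | intermediate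
11 | (2R,4E)-2-[(tert-butyldimethylsilyl)oxy]-4-{[(tert-butyldimethylsilyl)oxy]methyl}-8-{[(tert-butyldiphenylsilyl)oxy]methyl}-1-[(4-methoxybenzyl)oxy]nona-4,8-diene | C=C(CO[Si](c1ccccc1)(c1ccccc1)C(C)(C)C)CC/C=C(/CO[Si](C)(C)C(C)(C)C)C[C@@H](O[Si](C)(C)C(C)(C)C)COCc1ccc(OC)cc1 | intermediate
12 | (2R,4E)-2-[(tert-butyldimethylsilyl)oxy]-4-{[(tert-butyldimethylsilyl)oxy]methyl}-8-{[(tert-butyldiphenylsilyl)oxy]methyl}nona-4,8-dien-1-ol | C=C(CO[Si](c1ccccc1)(c1ccccc1)C(C)(C)C)CC/C=C(/CO[Si](C)(C)C(C)(C)C)C[C@@H](O[Si](C)(C)C(C)(C)C)CO | intermediate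
13 | (2R,4E)-2-[(tert-butyldimethylsilyl)oxy]-4-{[(tert-butyldimethylsilyl)oxy]methyl}-8-{[(tert-butyldiphenylsilyl)oxy]methyl}nona-4,8-dienal | C=C(CO[Si](c1ccccc1)(c1ccccc1)C(C)(C)C)CC/C=C(/CO[Si](C)(C)C(C)(C)C)C[C@@H](O[Si](C)(C)C(C)(C)C)C=O | intermediate
14 | tert-butyl (2Z,4R,6E)-4-[(tert-butyldimethylsilyl)oxy]-6-{[(tert-butyldimethylsilyl)oxy]methyl}-10-{[(tert-butyldiphenylsilyl)oxy]methyl}undeca-2,6,10-trienoate | C=C(CO[Si](c1ccccc1)(c1ccccc1)C(C)(C)C)CC/C=C(/CO[Si](C)(C)C(C)(C)C)C[C@@H](O[Si](C)(C)C(C)(C)C)/C=C\C(=O)OC(C)(C)C | intermediate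
15 | glycolic acid | OCC(=O)O | starting material
16 | 2-[(methoxycarbonyl)oxy]acetic acid | COC(=O)OCC(=O)O | intermediate
17 | S-ethyl 2-[(methoxycarbonyl)oxy]ethanethioate | CCSC(=O)COC(=O)OC | intermediate
18 | Michael adduct (acyclic; C6–C7 bond formed, methyl carbonate still on O6, tert-butyl ester on C11–C13, S-ethyl thioester at C5; not isolated) | CCSC(=O)[C@@H](OC(=O)OC)[C@H](CC(=O)OC(C)(C)C)[C@H](O[Si](C)(C)C(C)(C)C)C/C(CO[Si](C)(C)C(C)(C)C)=C\CCC(=C)CO[Si](c1ccccc1)(c1ccccc1)C(C)(C)C | intermediate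
19 | lactone thioester (6,7-trans γ-lactone; tert-butyl ester on C11, C11 epimers; S-ethyl thioester at C5; C6, C7, C8 as in the target) | CC(C)(C)OC(=O)C1C(=O)O[C@H](C(=O)SCC)[C@H]1[C@H](O[Si](C)(C)C(C)(C)C)C/C(CO[Si](C)(C)C(C)(C)C)=C\CCC(=C)CO[Si](c1ccccc1)(c1ccccc1)C(C)(C)C | intermediate
20 | lactone aldehyde (C5 formyl group on C6) | CC(C)(C)OC(=O)C1C(=O)O[C@H](C=O)[C@H]1[C@H](O[Si](C)(C)C(C)(C)C)C/C(CO[Si](C)(C)C(C)(C)C)=C\CCC(=C)CO[Si](c1ccccc1)(c1ccccc1)C(C)(C)C | intermediate
21 | vinyl lactone (C5 vinyl group on C6) | CC(C)(C)OC(=O)C1C(=O)O[C@H](C=C)[C@H]1[C@H](O[Si](C)(C)C(C)(C)C)C/C(CO[Si](C)(C)C(C)(C)C)=C\CCC(=C)CO[Si](c1ccccc1)(c1ccccc1)C(C)(C)C | intermediate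
22 | ten-membered carbocycle (germacra-1(10),4-dien-12,6-olide skeleton, both ring olefins cis in the ring; C11–CO2t-Bu, C8–OTBS, C14–OTBS, C15–OTBDPS) | CC(C)(C)OC(=O)C1C(=O)O[C@@H]2/C=C(/CO[Si](c3ccccc3)(c3ccccc3)C(C)(C)C)CC/C=C(/CO[Si](C)(C)C(C)(C)C)C[C@@H](O[Si](C)(C)C(C)(C)C)[C@@H]12 | intermediate
23 | C11 carboxylic acid of 22 (not isolated) | OC(=O)C1C(=O)O[C@@H]2/C=C(/CO[Si](c3ccccc3)(c3ccccc3)C(C)(C)C)CC/C=C(/CO[Si](C)(C)C(C)(C)C)C[C@@H](O[Si](C)(C)C(C)(C)C)[C@@H]12 | intermediate
24 | Mannich base, C11 carrying CO2H and CH2NEt2 (not isolated) | OC(=O)C1(CN(CC)CC)C(=O)O[C@@H]2/C=C(/CO[Si](c3ccccc3)(c3ccccc3)C(C)(C)C)CC/C=C(/CO[Si](C)(C)C(C)(C)C)C[C@@H](O[Si](C)(C)C(C)(C)C)[C@@H]12 | intermediate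
25 | α-methylene lactone (C8–OTBS, C14–OTBS, C15–OTBDPS) | C=C1C(=O)O[C@@H]2/C=C(/CO[Si](c3ccccc3)(c3ccccc3)C(C)(C)C)CC/C=C(/CO[Si](C)(C)C(C)(C)C)C[C@@H](O[Si](C)(C)C(C)(C)C)[C@@H]12 | intermediate
26 | C8,C14-diol (C15–OTBDPS) | C=C1C(=O)O[C@@H]2/C=C(/CO[Si](c3ccccc3)(c3ccccc3)C(C)(C)C)CC/C=C(/CO)C[C@@H](O)[C@@H]12 | intermediate
27 | hydroxy enal (C14 aldehyde, C8–OH, C15–OTBDPS) | C=C1C(=O)O[C@@H]2/C=C(/CO[Si](c3ccccc3)(c3ccccc3)C(C)(C)C)CC/C=C(/C=O)C[C@@H](O)[C@@H]12 | intermediate
28 | 15-O-tert-butyldiphenylsilyl ether of the target | C=C1C(=O)O[C@@H]2/C=C(/CO[Si](c3ccccc3)(c3ccccc3)C(C)(C)C)CC/C=C(/C=O)C[C@@H](OC(=O)[C@@H](C)CC)[C@@H]12 | intermediate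
29 | target: (6R,7R,8R)-15-hydroxy-8-[(S)-2-methylbutanoyloxy]-14-oxogermacra-1(10),4,11(13)-trien-12,6-olide (both ring olefins cis in the ring) | C=C1C(=O)O[C@@H]2/C=C(/CO)CC/C=C(/C=O)C[C@@H](OC(=O)[C@@H](C)CC)[C@@H]12 | target

**Totals.** Total step count: 20. Longest linear sequence: 17 steps (1, 2, 4–9, 12–20).

**Steps most likely to fail**

Step 12 (proposed new method). What may go wrong: the carbonate may shift from O6 to C6 in the enolate of 17 (Chan-type 1,2-shift) before the Michael addition; proton transfer may stop the cascade at the open Michael adduct; the enolate may attack the wrong face of C7. Fallback with known chemistry, setting out from 14 and coming back at 19: the chelated lithium enolate of S-ethyl 2-[(4-methoxybenzyl)oxy]ethanethioate F1 (from commercial (4-methoxybenzyloxy)acetic acid, EtSH and DCC) is added to 14 in an ordinary glycolate Michael addition to give the O6-protected adduct F2. DDQ frees the C6 hydroxyl to give the α-hydroxy thioester F3. ClCO2Me/pyridine then gives carbonate 18, this time isolated. LiN(SiMe3)2 (2.2 equiv) in THF closes the lactone by intramolecular Claisen acylation to 19, so the two bonds are made in two separate, precedented operations.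

Step 15. What may go wrong: oligomerisation through the C5 vinyl group, because closure onto the hindered 1,1-disubstituted olefin and the strain of the ten-membered ring make cyclisation slow. Fallback, setting out from 8 and coming back at 22: the ring is closed by a Nozaki–Hiyama–Kishi reaction and an allylic transposition instead.
- Pent-4-yn-1-ol is hydroiodinated (NaI, Me3SiCl, H2O, MeCN) to 4-iodopent-4-en-1-ol F4 and oxidised (Dess–Martin) to 4-iodopent-4-enal F5.
- Olefination of 8 with F5 as in step 4 gives iodo lactone F6. Steps 5–9 then give diol F7, bis-silyl ether F8, alcohol F9, aldehyde F10 and (Z)-enoate F11.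
- The annulation of step 12 with 17 gives lactone thioester F13 via Michael adduct F12.
- Because Pd/Et3SiH would reduce the iodoalkene, the thioester is reduced with i-Bu2AlH at −78 °C (after deprotonation of C11 with NaH) to aldehyde F14.
- CrCl2 with NiCl2 (cat.) in DMSO at high dilution closes the ring to the C5 carbinol F15, which carries an exocyclic methylene on C4.
- Ph3SiOReO3 (cat.) in Et2O effects the 1,3-transposition to the primary allylic alcohol F16, with C4=C5 in the ring.
- TBDPSCl/imidazole returns 22.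

Step 16. What may go wrong: loss of silyl ethers or premature decarboxylation during the Lewis-acidic ester cleavage, and conjugate addition of the amine to the new methylene lactone. Fallback, setting out from 22 and coming back at 25: the ester is deliberately removed with decarboxylation (silica gel, toluene, 110 °C) to the C11-unsubstituted lactone F17. Its lithium enolate (LiN(i-Pr)2, THF, −78 °C) is trapped with Eschenmoser's salt to give the dimethylaminomethyl lactone F18. Quaternisation with MeI and elimination with NaHCO3 then gives 25.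

**Further compounds**

F1 | step 12 | S-ethyl 2-[(4-methoxybenzyl)oxy]ethanethioate | CCSC(=O)COCc1ccc(OC)cc1
F2 | step 12 | Michael adduct with 4-methoxybenzyl ether on O6 | CCSC(=O)[C@@H](OCc1ccc(OC)cc1)[C@H](CC(=O)OC(C)(C)C)[C@H](O[Si](C)(C)C(C)(C)C)C/C(CO[Si](C)(C)C(C)(C)C)=C\CCC(=C)CO[Si](c1ccccc1)(c1ccccc1)C(C)(C)C
F3 | step 12 | α-hydroxy thioester (free O6–H) | CCSC(=O)[C@@H](O)[C@H](CC(=O)OC(C)(C)C)[C@H](O[Si](C)(C)C(C)(C)C)C/C(CO[Si](C)(C)C(C)(C)C)=C\CCC(=C)CO[Si](c1ccccc1)(c1ccccc1)C(C)(C)C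
F4 | step 15 | 4-iodopent-4-en-1-ol | C=C(I)CCCO
F5 | step 15 | 4-iodopent-4-enal | C=C(I)CCC=O
F6 | step 15 | (3E,5R)-3-(4-iodopent-4-en-1-ylidene)-5-{[(4-methoxybenzyl)oxy]methyl}oxolan-2-one | C=C(I)CC/C=C1/C(=O)O[C@@H](COCc2ccc(OC)cc2)C1
F7 | step 15 | (2R,4E)-4-(hydroxymethyl)-8-iodo-1-[(4-methoxybenzyl)oxy]nona-4,8-dien-2-ol | C=C(I)CC/C=C(/CO)C[C@@H](O)COCc1ccc(OC)cc1
F8 | step 15 | bis(tert-butyldimethylsilyl) ether of F7 | C=C(I)CC/C=C(/CO[Si](C)(C)C(C)(C)C)C[C@@H](O[Si](C)(C)C(C)(C)C)COCc1ccc(OC)cc1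
F9 | step 15 | primary alcohol (iodo analogue of 12) | C=C(I)CC/C=C(/CO[Si](C)(C)C(C)(C)C)C[C@@H](O[Si](C)(C)C(C)(C)C)CO
F10 | step 15 | aldehyde (iodo analogue of 13) | C=C(I)CC/C=C(/CO[Si](C)(C)C(C)(C)C)C[C@@H](O[Si](C)(C)C(C)(C)C)C=O
F11 | step 15 | (Z)-enoate (iodo analogue of 14) | C=C(I)CC/C=C(/CO[Si](C)(C)C(C)(C)C)C[C@@H](O[Si](C)(C)C(C)(C)C)/C=C\C(=O)OC(C)(C)C
F12 | step 15 | Michael adduct (iodo analogue of 18, not isolated) | CCSC(=O)[C@@H](OC(=O)OC)[C@H](CC(=O)OC(C)(C)C)[C@H](O[Si](C)(C)C(C)(C)C)C/C(CO[Si](C)(C)C(C)(C)C)=C\CCC(I)=C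
F13 | step 15 | lactone thioester (iodo analogue of 19) | CC(C)(C)OC(=O)C1C(=O)O[C@H](C(=O)SCC)[C@H]1[C@H](O[Si](C)(C)C(C)(C)C)C/C(CO[Si](C)(C)C(C)(C)C)=C\CCC(I)=C
F14 | step 15 | lactone aldehyde (iodo analogue of 20) | CC(C)(C)OC(=O)C1C(=O)O[C@H](C=O)[C@H]1[C@H](O[Si](C)(C)C(C)(C)C)C/C(CO[Si](C)(C)C(C)(C)C)=C\CCC(I)=C
F15 | step 15 | ten-membered C5 carbinol with exocyclic methylene on C4 (C5 epimers) | CC(C)(C)OC(=O)C1C(=O)O[C@@H]2C(O)C(=C)CC/C=C(/CO[Si](C)(C)C(C)(C)C)C[C@@H](O[Si](C)(C)C(C)(C)C)[C@@H]12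
F16 | step 15 | ten-membered primary allylic alcohol (free C15–OH, C4=C5 in the ring) | CC(C)(C)OC(=O)C1C(=O)O[C@@H]2/C=C(/CO)CC/C=C(/CO[Si](C)(C)C(C)(C)C)C[C@@H](O[Si](C)(C)C(C)(C)C)[C@@H]12
F17 | step 16 | C11-unsubstituted lactone (C11H2) | C1C(=O)O[C@@H]2/C=C(/CO[Si](c3ccccc3)(c3ccccc3)C(C)(C)C)CC/C=C(/CO[Si](C)(C)C(C)(C)C)C[C@@H](O[Si](C)(C)C(C)(C)C)[C@@H]12
F18 | step 16 | C11 dimethylaminomethyl lactone (C11 epimers) | CN(C)CC1C(=O)O[C@@H]2/C=C(/CO[Si](c3ccccc3)(c3ccccc3)C(C)(C)C)CC/C=C(/CO[Si](C)(C)C(C)(C)C)C[C@@H](O[Si](C)(C)C(C)(C)C)[C@@H]12
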